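The route rests on cutting the quinoid ring of the naphthazarin (C1–C4, C4a, C8a), which is oxygenated at C1 and C4, unsubstituted at C3 and carries its only carbon substituent at C2. A Dötz benzannulation assembles this ring in one operation, forming C4–C3, C2–C1 and C1–C8a: the carbene carbon on the preformed arene becomes C4, a terminal alkyne supplies C3 and C2 with C1′ already (R)-configured at the propargylic position, and a carbonyl ligand becomes C1, giving C1–OH and C4–OMe differentiated for quinone formation. The precursors are a pentacarbonylchromium methoxycarbene on a 2,5-bis(methoxymethoxy)phenyl ring (MOM ethers, removable in dilute acid) and the (R)-TBS ether of 6-methylhept-5-en-1-yn-3-ol. Oxidation, deprotection and esterification finish.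

Key step: step 8

Assumption: 3,4-dimethylpent-3-enoic acid is taken as a purchasable building block and used as bought; naphthazarins are drawn as the tautomer with the quinone on the side-chain ring.

Step 1
Reactants: 1 2-bromobenzene-1,4-diol (bromohydroquinone)
Product: 2 2-bromo-1,4-bis(methoxymethoxy)benzene
Conditions: MOMCl, i-Pr2NEt, CH2Cl2, 0 °C → rt
Reagents that add atoms: chloromethyl methyl ether, COCCl
Why: Double O-alkylation of the hydroquinone with the α-chloro ether and Hünig's base (MOM acetal protection) is routine and gives ethers that should survive organolithium, carbene and cerium(IV) chemistry but leave in dilute acid, unlike methyl ethers on a 5,8-dialkoxyquinone.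

Step 2
Reactants: 2 2-bromo-1,4-bis(methoxymethoxy)benzene; 3 chromium hexacarbonyl
Product: 6 pentacarbonyl{[2,5-bis(methoxymethoxy)phenyl](methoxy)methylidene}chromium, via aryllithium 4 (not isolated), via lithium acyl chromate 5 (not isolated)
Conditions: n-BuLi, THF, −78 °C; 3, −78 °C → rt; then Me3OBF4, CH2Cl2, 0 °C
Reagents that add atoms: trimethyloxonium tetrafluoroborate, C[O+](C)C.F[B-](F)(F)F
Why: Fischer carbene synthesis: fast bromine–lithium exchange gives the chelated aryllithium, which adds to a carbonyl ligand of chromium hexacarbonyl, and the acyl chromate is O-methylated by Meerwein's salt, a hard electrophile that reacts at the acyl oxygen.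

Step 3
Reactants: 7 4-methylpent-3-enoic acid
Product: 9 N-methoxy-N,4-dimethylpent-3-enamide, via acyl imidazolide 8 (not isolated)
Conditions: CDI, CH2Cl2, rt; then MeNHOMe·HCl, rt
Reagents that add atoms: N,O-dimethylhydroxylamine hydrochloride, CNOC.Cl
Why: Weinreb amide formation through the acyl imidazolide runs near neutral pH, so the β,γ-double bond should not be drawn into conjugation.

Step 4
Reactants: 9 N-methoxy-N,4-dimethylpent-3-enamide; 10 ethynyltrimethylsilane
Product: 13 6-methyl-1-(trimethylsilyl)hept-5-en-1-yn-3-one, via lithium silylacetylide 11 (not isolated), via tetrahedral lithium adduct 12 (not isolated)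
Conditions: 10, n-BuLi, THF, −78 °C; then 9, −78 → −20 °C; AcOH quench
Reagents that add atoms: none
Why: Weinreb ketone synthesis: the lithium acetylide adds once because the five-membered N-methoxy chelate holds the tetrahedral adduct until the cold acetic acid quench, which releases the ynone without exposing it to base.

Step 5
Reactants: 13 6-methyl-1-(trimethylsilyl)hept-5-en-1-yn-3-one
Product: 14 (3R)-6-methyl-1-(trimethylsilyl)hept-5-en-1-yn-3-ol
Conditions: Ru[(R,R)-TsDPEN](p-cymene) (2 mol%), i-PrOH, rt
Reagents that add atoms: none
Why: Noyori asymmetric transfer hydrogenation of an alkynyl ketone: the base-free 16-electron Ru amide takes hydrogen from 2-propanol and delivers it through the six-membered Ru–H/N–H transition state to one carbonyl face, the alkynyl group occupying the site that aryl takes in aryl ketones, so the (R,R)-ligand should set the (R)-carbinol.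

Step 6
Reactants: 14 (3R)-6-methyl-1-(trimethylsilyl)hept-5-en-1-yn-3-ol
Product: 15 tert-butyldimethyl{[(3R)-6-methyl-1-(trimethylsilyl)hept-5-en-1-yn-3-yl]oxy}silane
Conditions: TBSCl, imidazole, DMF, rt
Reagents that add atoms: tert-butyldimethylsilyl chloride, CC(C)(C)[Si](C)(C)Cl
Why: Imidazole-promoted silylation of the secondary propargylic alcohol (TBS protection) goes at oxygen only and leaves the stereocentre untouched; it precedes C-desilylation so that no volatile free alkynol is handled.

Step 7
Reactants: 15 tert-butyldimethyl{[(3R)-6-methyl-1-(trimethylsilyl)hept-5-en-1-yn-3-yl]oxy}silane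
Product: 16 tert-butyldimethyl{[(3R)-6-methylhept-5-en-1-yn-3-yl]oxy}silane
Conditions: K2CO3 (0.2 equiv), MeOH, rt
Reagents that add atoms: none
Why: Base-catalysed methanolysis of the alkynyl C–Si bond (protodesilylation) is selective because methoxide attacks the unhindered trimethylsilyl group and expels a stabilised acetylide, while the tert-butyldimethylsilyl ether is inert to K2CO3 in methanol.

Step 8
Reactants: 6 pentacarbonyl{[2,5-bis(methoxymethoxy)phenyl](methoxy)methylidene}chromium; 16 tert-butyldimethyl{[(3R)-6-methylhept-5-en-1-yn-3-yl]oxy}silane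
Product: 18 2-[(1R)-1-(tert-butyldimethylsilyloxy)-4-methylpent-3-enyl]-4-methoxy-5,8-bis(methoxymethoxy)naphthalen-1-ol, via tricarbonylchromium naphthol complex 17 (not isolated)
Conditions: THF (0.05 M), 50 °C, Ar; then air, Et2O, rt
Reagents that add atoms: none
Why: Thermal loss of one CO from 6 lets the alkyne coordinate and insert into the Cr=C bond (C4–C3), CO insertion into the resulting vinylcarbene gives a chromium-bound vinylketene (C2–C1), and 6π electrocyclisation onto the free ortho carbon of the aryl ring (C1–C8a) followed by enolisation gives the Cr(CO)3-bound naphthol 17, from which air releases 18. The closest known reaction type is the Dötz benzannulation of aryl(alkoxy)carbene chromium complexes with terminal alkynes, propargylic silyl ethers included. The single new ring (C1–C4, C4a, C8a) is closed by electrocyclic ring closure of the metal-bound dienylketene, the end of a formal [3+2+1] assembly. No stereocentre is formed; C1′ lies outside the reacting atoms, is not epimerisable under these neutral conditions and should be carried through unchanged. The step needs regioselective insertion, secured by the terminal alkyne, whose unsubstituted carbon bonds to the carbene carbon so that the carbon bearing the bulky silyloxyalkyl group ends up next to the CO-derived C1, and it needs a single site of closure, secured because the other ortho position of the aryl ring carries a MOM ether. Phenol formation over closure without CO uptake is favoured by the alkoxy carbene, THF and moderate temperature.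

Step 9
Reactants: 18 2-[(1R)-1-(tert-butyldimethylsilyloxy)-4-methylpent-3-enyl]-4-methoxy-5,8-bis(methoxymethoxy)naphthalen-1-ol
Product: 19 2-[(1R)-1-(tert-butyldimethylsilyloxy)-4-methylpent-3-enyl]-5,8-bis(methoxymethoxy)naphthalene-1,4-dione
Conditions: CAN, MeCN–H2O (4:1), 0 °C
Reagents that add atoms: water, O
Why: Cerium(IV) oxidative demethylation of a 4-methoxy-1-naphthol: two one-electron oxidations, attack of water at C4 and loss of methanol should give the 1,4-quinone on the ring that carries the free hydroxyl within minutes at 0 °C, conditions under which the MOM ethers, the silyl ether and the trisubstituted alkene should persist.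

Step 10
Reactants: 19 2-[(1R)-1-(tert-butyldimethylsilyloxy)-4-methylpent-3-enyl]-5,8-bis(methoxymethoxy)naphthalene-1,4-dione
Product: 20 5,8-dihydroxy-2-((1R)-1-hydroxy-4-methylpent-3-enyl)naphthalene-1,4-dione
Conditions: 2 M H2SO4 (aq), THF, rt → 40 °C
Reagents that add atoms: none
Why: Acid-catalysed hydrolysis cleaves in one operation the two aryl MOM acetals, whose leaving phenols are stabilised by hydrogen bonding to the peri carbonyls, and the secondary silyl ether; sulfuric acid offers no nucleophilic counter-ion to add to the quinone, and water as the only nucleophile at mild temperature should leave C1′ and the alkene unchanged.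

Step 11
Reactants: 20 5,8-dihydroxy-2-((1R)-1-hydroxy-4-methylpent-3-enyl)naphthalene-1,4-dione; 21 3,4-dimethylpent-3-enoic acid
Product: 22 (1R)-1-(5,8-dihydroxy-1,4-dioxo-1,4-dihydronaphthalen-2-yl)-4-methylpent-3-enyl 3,4-dimethylpent-3-enoate (CNP0163639.1)
Conditions: DCC, DMAP (cat.), CH2Cl2, 0 °C → rt
Reagents that add atoms: none
Why: Steglich esterification (DCC activation, DMAP acyl transfer) should acylate only the side-chain alcohol because both naphthazarin hydroxyls are tied up in strong hydrogen bonds to the quinone carbonyls, and since the C1′–O bond is not broken the (R) configuration is kept.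

Compound list
1 | 2-bromobenzene-1,4-diol (bromohydroquinone) | Oc1ccc(O)c(Br)c1 | starting material
2 | 2-bromo-1,4-bis(methoxymethoxy)benzene | COCOc1ccc(OCOC)c(Br)c1 | intermediate
3 | chromium hexacarbonyl | O=C=[Cr](=C=O)(=C=O)(=C=O)(=C=O)=C=O | starting material
4 | [2,5-bis(methoxymethoxy)phenyl]lithium (formed in the flask, not isolated) | [Li]c1cc(OCOC)ccc1OCOC | intermediate
5 | lithium pentacarbonyl[2,5-bis(methoxymethoxy)benzoyl]chromate (formed in the flask, not isolated) | [Li+].[O-]C(=[Cr](=C=O)(=C=O)(=C=O)(=C=O)=C=O)c1cc(OCOC)ccc1OCOC | intermediate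
6 | pentacarbonyl{[2,5-bis(methoxymethoxy)phenyl](methoxy)methylidene}chromium | COC(=[Cr](=C=O)(=C=O)(=C=O)(=C=O)=C=O)c1cc(OCOC)ccc1OCOC | intermediate
7 | 4-methylpent-3-enoic acid | CC(C)=CCC(O)=O | starting material
8 | 1-(1H-imidazol-1-yl)-4-methylpent-3-en-1-one, the acyl imidazolide (formed in the flask, not isolated) | CC(C)=CCC(=O)n1ccnc1 | intermediate
9 | N-methoxy-N,4-dimethylpent-3-enamide | CC(C)=CCC(=O)N(C)OC | intermediate
10 | ethynyltrimethylsilane (trimethylsilylacetylene) | C#C[Si](C)(C)C | starting material
11 | lithium (trimethylsilyl)acetylide (formed in the flask, not isolated) | [Li]C#C[Si](C)(C)C | intermediate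
12 | lithium 3-[methoxy(methyl)amino]-6-methyl-1-(trimethylsilyl)hept-5-en-1-yn-3-olate, the tetrahedral adduct of 11 and 9 (formed in the flask, not isolated) | CC(C)=CCC(O[Li])(C#C[Si](C)(C)C)N(C)OC | intermediate
13 | 6-methyl-1-(trimethylsilyl)hept-5-en-1-yn-3-one | CC(C)=CCC(=O)C#C[Si](C)(C)C | intermediate
14 | (3R)-6-methyl-1-(trimethylsilyl)hept-5-en-1-yn-3-ol | CC(C)=CC[C@@H](O)C#C[Si](C)(C)C | intermediate
15 | tert-butyldimethyl{[(3R)-6-methyl-1-(trimethylsilyl)hept-5-en-1-yn-3-yl]oxy}silane | CC(C)=CC[C@@H](O[Si](C)(C)C(C)(C)C)C#C[Si](C)(C)C | intermediate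
16 | tert-butyldimethyl{[(3R)-6-methylhept-5-en-1-yn-3-yl]oxy}silane | CC(C)=CC[C@@H](O[Si](C)(C)C(C)(C)C)C#C | intermediate
17 | tricarbonylchromium complex of 18, Cr(CO)3 η6-bound to the ring C1–C4/C4a/C8a (formed in the flask, not isolated; the η6 bond is not written in the SMILES, which shows arene plus Cr(CO)3 fragment) | CC(C)=CC[C@@H](O[Si](C)(C)C(C)(C)C)c1cc(OC)c2c(OCOC)ccc(OCOC)c2c1O.O=C=[Cr](=C=O)=C=O | intermediate
18 | 2-[(1R)-1-(tert-butyldimethylsilyloxy)-4-methylpent-3-enyl]-4-methoxy-5,8-bis(methoxymethoxy)naphthalen-1-ol | CC(C)=CC[C@@H](O[Si](C)(C)C(C)(C)C)c1cc(OC)c2c(OCOC)ccc(OCOC)c2c1O | intermediate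
19 | 2-[(1R)-1-(tert-butyldimethylsilyloxy)-4-methylpent-3-enyl]-5,8-bis(methoxymethoxy)naphthalene-1,4-dione | CC(C)=CC[C@@H](O[Si](C)(C)C(C)(C)C)C1=CC(=O)c2c(OCOC)ccc(OCOC)c2C1=O | intermediate
20 | 5,8-dihydroxy-2-[(1R)-1-hydroxy-4-methylpent-3-enyl]naphthalene-1,4-dione | CC(C)=CC[C@@H](O)C1=CC(=O)c2c(O)ccc(O)c2C1=O | intermediate
21 | 3,4-dimethylpent-3-enoic acid | CC(C)=C(C)CC(O)=O | starting material
22 | (1R)-1-(5,8-dihydroxy-1,4-dioxo-1,4-dihydronaphthalen-2-yl)-4-methylpent-3-enyl 3,4-dimethylpent-3-enoate (CNP0163639.1) | CC(C)=CC[C@@H](OC(=O)CC(C)=C(C)C)C1=CC(=O)c2c(O)ccc(O)c2C1=O | target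

Total step count: 11. Longest linear sequence: 9 steps (steps 3 to 11, from 7 to 22); the carbene arm (steps 1 and 2) joins at step 8.

Steps most likely to fail

Step 8. After alkyne insertion the chromium intermediate may close without taking up CO. The electron-rich, chromium-bound naphthol may also expel silanol from the benzylic position, or be over-oxidised while the metal is removed in air. Fallback, setting out from 6 and 16 and coming back at 18: the annulation is run in THF at 55 °C with acetic anhydride and triethylamine in the flask, so that the phenol is acetylated as soon as it forms and never exists free. Air decomplexation should then give the bench-stable aryl acetate 2-[(1R)-1-(tert-butyldimethylsilyloxy)-4-methylpent-3-enyl]-4-methoxy-5,8-bis(methoxymethoxy)naphthalen-1-yl acetate F1. Deacetylation with K2CO3 in degassed methanol at 0 °C just before use should regenerate 18, which then goes directly into step 9.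

Step 10. The acid exposure needed to hydrolyse the MOM ethers may ionise the freed C1′ carbinol, with loss of configuration. It may also let the carbinol oxygen add to the protonated trisubstituted alkene, closing a tetrahydrofuran. Fallback, setting out from 19 and coming back at 22: HF·pyridine in THF should remove only the silyl ether and give 2-[(1R)-1-hydroxy-4-methylpent-3-enyl]-5,8-bis(methoxymethoxy)naphthalene-1,4-dione F2. Steglich esterification of this alcohol with 21 should give (1R)-1-[5,8-bis(methoxymethoxy)-1,4-dioxo-1,4-dihydronaphthalen-2-yl]-4-methylpent-3-enyl 3,4-dimethylpent-3-enoate F3. The two MOM ethers are then cleaved last with bromotrimethylsilane in CH2Cl2 at −30 °C and aqueous work-up, so that no free carbinol ever meets acid, to give 22.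

Step 5. The basic Ru amide may shift the β,γ-double bond into conjugation or be quenched by the acidic CH2 between carbonyl and alkene, and facial discrimination between the CH2 and silylalkynyl flanks may be incomplete. The sense of induction would be checked on 14 by Mosher ester analysis. Fallback, setting out from 13 and coming back at 14: Midland reduction with (R)-Alpine-Borane (from (+)-α-pinene and 9-BBN), neat at rt. This is a stoichiometric chiral trialkylborane that transfers hydride through a neutral cyclic transition state, with the slim alkynyl group as the small substituent, and is known to give (R)-propargylic alcohols from alkynyl ketones. No compound outside the list is made (F0).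

Further compounds
F1 | step 8 | 2-[(1R)-1-(tert-butyldimethylsilyloxy)-4-methylpent-3-enyl]-4-methoxy-5,8-bis(methoxymethoxy)naphthalen-1-yl acetate | CC(C)=CC[C@@H](O[Si](C)(C)C(C)(C)C)c1cc(OC)c2c(OCOC)ccc(OCOC)c2c1OC(C)=O
F2 | step 10 | 2-[(1R)-1-hydroxy-4-methylpent-3-enyl]-5,8-bis(methoxymethoxy)naphthalene-1,4-dione | CC(C)=CC[C@@H](O)C1=CC(=O)c2c(OCOC)ccc(OCOC)c2C1=O
F3 | step 10 | (1R)-1-[5,8-bis(methoxymethoxy)-1,4-dioxo-1,4-dihydronaphthalen-2-yl]-4-methylpent-3-enyl 3,4-dimethylpent-3-enoate | CC(C)=CC[C@@H](OC(=O)CC(C)=C(C)C)C1=CC(=O)c2c(OCOC)ccc(OCOC)c2C1=O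
F0 | step 5 | none | none
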